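**Retrosynthetic overview**
1. Feature: the target is an ArCH2–C(=O)–Ar dimer of one benzophenone. Each inner benzene ring carries, in ring order, 2,6-dimethoxybenzoyl, OH, H, CH3, OCH3 and a one-carbon arm (CH2 on ring A, C=O on ring B).
2. Last disconnection: the CH2–C(=O) bond between the two arms. The laterally lithiated O-silyl monomer adds to the aldehyde made from the same monomer, followed by oxidation and desilylation.
3. The aldehyde comes from the monomer by photoenolisation, O2 trapping and dehydration of the peroxide. The 1,5-hydrogen shift to the excited ketone reaches only the ketone-flanked CH3.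
4. Key disconnection: the inner ring splits into C(aroyl)–C(OH)–CH and C(CH3)–C(OCH3)–C(CH3). The first unit is the central, C3 and terminal carbons of a 1-aryl-1,3-diketone bis(silyl enol ether). The second is C4–C3–C2 of silylated 3-methoxypentane-2,4-dione. They are joined by a formal [3+3] cyclocondensation.
5. Ring order: the outer dimethoxyphenyl ring is bought. The inner ring is the only ring built, once, and it serves both halves.

Key step: step 6

Remark: the target SMILES has no stereocentre, no stereogenic double bond and no stereodescriptor. The aryl–carbonyl axes are taken as freely rotating, so the compound is treated as achiral and no enantioselective step is needed.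

**Step 1**
Reactants: 1 2',6'-dimethoxyacetophenone; 2 ethyl acetate
Product: 3 1-(2,6-dimethoxyphenyl)butane-1,3-dione
Conditions: NaH, EtOAc (excess), THF, reflux; then aq HCl
Reagents that add atoms: none
Why: Crossed Claisen condensation, in which the sodium enolate of the methyl ketone is acylated by ethyl acetate, the hindered aryl ketone cannot serve as acceptor, and irreversible deprotonation of the β-diketone drives the equilibrium.

**Step 2**
Reactants: 3 1-(2,6-dimethoxyphenyl)butane-1,3-dione
Product: 5 (1Z)-1-(2,6-dimethoxyphenyl)-1,3-bis(trimethylsilyloxy)buta-1,3-diene, via (3Z)-4-(2,6-dimethoxyphenyl)-4-(trimethylsilyloxy)but-3-en-2-one 4 (not isolated)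
Conditions: TMSOTf (2.3 equiv), Et3N, Et2O, 0 °C → rt; decant from the ammonium salt, concentrate, use without chromatography
Reagents that add atoms: trimethylsilyl triflate, C[Si](C)(C)OS(=O)(=O)C(F)(F)F
Why: Soft enolisation and O-silylation with silyl triflate and amine, a known one-flask route from 1,3-diketones to 1,3-bis(silyl enol ethers), in which the enolised diketone is silylated first to 4 and the remaining methyl ketone then gives its terminal silyl enol ether, the only enolisable position left.

**Step 3**
Reactants: 6 acetylacetone (pentane-2,4-dione)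
Product: 7 3-diazopentane-2,4-dione
Conditions: 4-acetamidobenzenesulfonyl azide, Et3N, MeCN, 0 °C → rt
Reagents that add atoms: 4-acetamidobenzenesulfonyl azide, CC(=O)Nc1ccc(cc1)S(=O)(=O)N=[N+]=[N-]
Why: Regitz diazo transfer, in which the diketone enolate attacks the terminal nitrogen of the sulfonyl azide and the adduct collapses to the stabilised diazo diketone and the sulfonamide.

**Step 4**
Reactants: 7 3-diazopentane-2,4-dione
Product: 8 3-methoxypentane-2,4-dione
Conditions: Rh2(OAc)4 (1 mol %), MeOH, CH2Cl2, reflux
Reagents that add atoms: methanol, CO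
Why: Rhodium-carbenoid O–H insertion, in which the electrophilic diacyl carbenoid should be captured by methanol faster than it rearranges, placing the methoxy group on the central carbon.

**Step 5**
Reactants: 8 3-methoxypentane-2,4-dione
Product: 9 (3E)-3-methoxy-4-(trimethylsilyloxy)pent-3-en-2-one
Conditions: TMSCl, Et3N, pentane, rt; filter, distil
Reagents that add atoms: chlorotrimethylsilane, C[Si](C)(C)Cl
Why: O-silylation of an enolised 1,3-diketone with chlorosilane and amine, the standard preparation of 3-silyloxy-2-en-1-ones, and the two equivalent acetyl groups allow only one constitutional isomer.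

**Step 6**
Reactants: 5 (1Z)-1-(2,6-dimethoxyphenyl)-1,3-bis(trimethylsilyloxy)buta-1,3-diene; 9 (3E)-3-methoxy-4-(trimethylsilyloxy)pent-3-en-2-one
Product: 12 (2,6-dimethoxyphenyl)(6-hydroxy-3-methoxy-2,4-dimethylphenyl)methanone, via (1Z,5E)-1-(2,6-dimethoxyphenyl)-6-methoxy-5-methyl-1-(trimethylsilyloxy)octa-1,5-diene-3,7-dione 10 (not isolated), via 6-(2,6-dimethoxybenzoyl)-5-hydroxy-4-methoxy-3,5-dimethylcyclohex-3-en-1-one 11 (not isolated)
Conditions: TiCl4 (1.1 equiv), CH2Cl2 (concentrated), −78 → 20 °C; then 10 % aq HCl
Reagents that add atoms: none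
Why: TiCl4 binds the ketone and neighbouring methoxy oxygen of 9, the terminal CH2 carbon of diene 5 (its most nucleophilic and least hindered position) adds to the silyloxy-bearing β-carbon, and expulsion of silanolate gives the open-chain enedione 10, which is the first ring C–C bond. The surviving aryl silyl enol ether, the former central carbon of 5, then attacks the titanium-activated methyl ketone in an intramolecular Mukaiyama aldol, a 6-(enolexo)-exo-trig closure of the only new ring, to give 11 (second ring C–C bond), and loss of water with keto–enol tautomerisation aromatises to 12. The closest known reaction type is the titanium-mediated formal [3+3] cyclocondensation of 1,3-bis(silyl enol ethers) with 3-silyloxy-2-en-1-ones, established for diketone-derived dienes (giving 2-acylphenols) and for enones carrying a heteroatom at C2. The two stereocentres of 11 are transient and vanish on aromatisation, so no stereocontrol is required. The step needs the order terminal carbon first and central carbon second, which is inherent in the vinylogous reactivity of the diene and puts OH beside the aroyl group, while the dielectrophile offers no regiochemical choice because both electrophilic carbons carry methyl and flank the same C–OMe. The tetra-ortho-substituted aryl–CO–aryl linkage is already present in 5, so its crowding has to be overcome only in an intramolecular closure driven by aromatisation.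

**Step 7**
Reactants: 12 (2,6-dimethoxyphenyl)(6-hydroxy-3-methoxy-2,4-dimethylphenyl)methanone
Product: 13 {6-[(tert-butyldimethylsilyl)oxy]-3-methoxy-2,4-dimethylphenyl}(2,6-dimethoxyphenyl)methanone
Conditions: TBSOTf, 2,6-lutidine, CH2Cl2, 0 °C → rt
Reagents that add atoms: tert-butyldimethylsilyl triflate, CC(C)(C)[Si](C)(C)OS(=O)(=O)C(F)(F)F
Why: Silyl ether formation with a silyl triflate reactive enough for a hindered hydrogen-bonded phenol; capping the OH switches off the excited-state proton transfer that would quench the ketone in step 8, and the silyl group offers no abstractable C–H next to oxygen.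

**Step 8**
Reactants: 13 {6-[(tert-butyldimethylsilyl)oxy]-3-methoxy-2,4-dimethylphenyl}(2,6-dimethoxyphenyl)methanone
Product: 16 3-[(tert-butyldimethylsilyl)oxy]-2-(2,6-dimethoxybenzoyl)-6-methoxy-5-methylbenzaldehyde, via rac-8-[(tert-butyldimethylsilyl)oxy]-1-(2,6-dimethoxyphenyl)-5-methoxy-6-methyl-1,4-dihydro-2,3-benzodioxin-1-ol 14 (not isolated), via 3-[(tert-butyldimethylsilyl)oxy]-2-(2,6-dimethoxybenzoyl)-6-methoxy-5-methylbenzyl peroxyacetate 15 (not isolated)
Conditions: O2 (1 atm), hν (365 nm, Pyrex), C6H6, 10–15 °C; then in the dark Ac2O, Et3N, DMAP (cat.), 0 °C → rt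
Reagents that add atoms: oxygen, O=O
Why: Photoenolisation of an o-alkylaryl ketone with oxygen trapping, in which the excited ketone abstracts hydrogen through a six-membered transition state that only the flanking C2 methyl can reach (the C4 methyl is para and remote), the hydroxy-o-quinodimethane adds O2 in [4+2] fashion to the racemic peroxy-hemiketal 14, and in the dark acetylation of its ring-opened hydroperoxide form to 15 and Kornblum–DeLaMare-type elimination of acetate give the aldehyde, erasing the transient stereocentre and keeping the photolabile product out of the light.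

**Step 9**
Reactants: 13 {6-[(tert-butyldimethylsilyl)oxy]-3-methoxy-2,4-dimethylphenyl}(2,6-dimethoxyphenyl)methanone; 16 3-[(tert-butyldimethylsilyl)oxy]-2-(2,6-dimethoxybenzoyl)-6-methoxy-5-methylbenzaldehyde
Product: 18 rac-1,2-bis{3-[(tert-butyldimethylsilyl)oxy]-2-(2,6-dimethoxybenzoyl)-6-methoxy-5-methylphenyl}ethan-1-ol, via laterally lithiated 13 (lithium o-quinodimethane enolate, drawn as the benzyllithium) 17 (not isolated)
Conditions: 13, LiTMP (from 2,2,6,6-tetramethylpiperidine and n-BuLi), THF, −78 °C; then 16 in THF, −78 → −40 °C; AcOH quench at −78 °C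
Reagents that add atoms: none
Why: Lateral lithiation and aldol-type addition, the ketone counterpart of o-toluate anion chemistry, in which the hydride-free amide base is guided by the ketone oxygen to the ortho methyl group, the resulting enolate 17 adds through its benzylic carbon to the aldehyde of 16 (the only accessible electrophile, since both diaryl ketones are tetra-ortho-blocked), and the new carbinol centre forms as a racemate that step 10 erases.

**Step 10**
Reactants: 18 rac-1,2-bis{3-[(tert-butyldimethylsilyl)oxy]-2-(2,6-dimethoxybenzoyl)-6-methoxy-5-methylphenyl}ethan-1-ol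
Product: 19 1,2-bis{3-[(tert-butyldimethylsilyl)oxy]-2-(2,6-dimethoxybenzoyl)-6-methoxy-5-methylphenyl}ethan-1-one
Conditions: Dess–Martin periodinane, pyridine, CH2Cl2, 0 °C → rt
Reagents that add atoms: none
Why: Dess–Martin oxidation of a secondary benzylic alcohol under pyridine-buffered conditions, which tolerates aryl silyl ethers, methyl ethers and aryl methyl groups, drains any lactol tautomer of 18 through its open form, and avoids acid that could dehydrate such a lactol.

**Step 11**
Reactants: 19 1,2-bis{3-[(tert-butyldimethylsilyl)oxy]-2-(2,6-dimethoxybenzoyl)-6-methoxy-5-methylphenyl}ethan-1-one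
Product: 20 acredinone B, 1,2-bis[2-(2,6-dimethoxybenzoyl)-3-hydroxy-6-methoxy-5-methylphenyl]ethan-1-one
Conditions: TBAF buffered with AcOH, THF, 0 °C
Reagents that add atoms: none
Why: Fluoride-induced cleavage of the two aryl silyl ethers, buffered so that neither phenoxide nor the enolate of the benzyl ketone builds up and intramolecular aldol closure onto an aroyl ketone is avoided, while all methyl ethers stay untouched.

**Compound list**
1 | 2',6'-dimethoxyacetophenone | CC(=O)c1c(OC)cccc1OC | starting material
2 | ethyl acetate | CCOC(C)=O | starting material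
3 | 1-(2,6-dimethoxyphenyl)butane-1,3-dione | CC(=O)CC(=O)c1c(OC)cccc1OC | intermediate
4 | (3Z)-4-(2,6-dimethoxyphenyl)-4-(trimethylsilyloxy)but-3-en-2-one (not isolated) | CC(=O)/C=C(\O[Si](C)(C)C)c1c(OC)cccc1OC | intermediate
5 | (1Z)-1-(2,6-dimethoxyphenyl)-1,3-bis(trimethylsilyloxy)buta-1,3-diene | C=C(O[Si](C)(C)C)/C=C(\O[Si](C)(C)C)c1c(OC)cccc1OC | intermediate
6 | acetylacetone (pentane-2,4-dione) | CC(=O)CC(C)=O | starting material
7 | 3-diazopentane-2,4-dione | CC(=O)C(=[N+]=[N-])C(C)=O | intermediate
8 | 3-methoxypentane-2,4-dione | CC(=O)C(OC)C(C)=O | intermediate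
9 | (3E)-3-methoxy-4-(trimethylsilyloxy)pent-3-en-2-one | CC(=O)/C(OC)=C(/C)O[Si](C)(C)C | intermediate
10 | (1Z,5E)-1-(2,6-dimethoxyphenyl)-6-methoxy-5-methyl-1-(trimethylsilyloxy)octa-1,5-diene-3,7-dione (drawn titanium-free, not isolated) | CC(=O)/C(OC)=C(/C)CC(=O)/C=C(\O[Si](C)(C)C)c1c(OC)cccc1OC | intermediate
11 | 6-(2,6-dimethoxybenzoyl)-5-hydroxy-4-methoxy-3,5-dimethylcyclohex-3-en-1-one (racemic, relative configuration undefined, not isolated) | COc1cccc(OC)c1C(=O)C1C(=O)CC(C)=C(OC)C1(C)O | intermediate
12 | (2,6-dimethoxyphenyl)(6-hydroxy-3-methoxy-2,4-dimethylphenyl)methanone | COc1cccc(OC)c1C(=O)c1c(O)cc(C)c(OC)c1C | intermediate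
13 | {6-[(tert-butyldimethylsilyl)oxy]-3-methoxy-2,4-dimethylphenyl}(2,6-dimethoxyphenyl)methanone | COc1cccc(OC)c1C(=O)c1c(O[Si](C)(C)C(C)(C)C)cc(C)c(OC)c1C | intermediate
14 | rac-8-[(tert-butyldimethylsilyl)oxy]-1-(2,6-dimethoxyphenyl)-5-methoxy-6-methyl-1,4-dihydro-2,3-benzodioxin-1-ol (not isolated) | COc1cccc(OC)c1C1(O)OOCc2c(OC)c(C)cc(O[Si](C)(C)C(C)(C)C)c12 | intermediate
15 | 3-[(tert-butyldimethylsilyl)oxy]-2-(2,6-dimethoxybenzoyl)-6-methoxy-5-methylbenzyl peroxyacetate (not isolated) | CC(=O)OOCc1c(OC)c(C)cc(O[Si](C)(C)C(C)(C)C)c1C(=O)c1c(OC)cccc1OC | intermediate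
16 | 3-[(tert-butyldimethylsilyl)oxy]-2-(2,6-dimethoxybenzoyl)-6-methoxy-5-methylbenzaldehyde | COc1cccc(OC)c1C(=O)c1c(O[Si](C)(C)C(C)(C)C)cc(C)c(OC)c1C=O | intermediate
17 | laterally lithiated 13, lithium o-quinodimethane enolate drawn as the benzyllithium (not isolated) | [Li]Cc1c(OC)c(C)cc(O[Si](C)(C)C(C)(C)C)c1C(=O)c1c(OC)cccc1OC | intermediate
18 | rac-1,2-bis{3-[(tert-butyldimethylsilyl)oxy]-2-(2,6-dimethoxybenzoyl)-6-methoxy-5-methylphenyl}ethan-1-ol | COc1cccc(OC)c1C(=O)c1c(O[Si](C)(C)C(C)(C)C)cc(C)c(OC)c1CC(O)c1c(OC)c(C)cc(O[Si](C)(C)C(C)(C)C)c1C(=O)c1c(OC)cccc1OC | intermediate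
19 | 1,2-bis{3-[(tert-butyldimethylsilyl)oxy]-2-(2,6-dimethoxybenzoyl)-6-methoxy-5-methylphenyl}ethan-1-one | COc1cccc(OC)c1C(=O)c1c(O[Si](C)(C)C(C)(C)C)cc(C)c(OC)c1CC(=O)c1c(OC)c(C)cc(O[Si](C)(C)C(C)(C)C)c1C(=O)c1c(OC)cccc1OC | intermediate
20 | acredinone B | COc1cccc(OC)c1C(=O)c1c(O)cc(C)c(OC)c1CC(=O)c1c(OC)c(C)cc(O)c1C(=O)c1c(OC)cccc1OC | target

**Total step count:** 11
**Longest linear sequence:** 9 steps (6 → 7 → 8 → 9 → 12 → 13 → 16 → 18 → 19 → 20)

**Steps most likely to fail**

Step 6. The second C–C bond formation at the crowded central carbon may be slower than protodesilylation of the diene. The Lewis acid may also remove a methyl ether ortho to the ketone. The fallback sets out from 9 and comes back at 12. It keeps the dielectrophile, closes the ring with an unhindered ester diene and installs the aryl ketone afterwards by carbonyl addition.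
- Compound 9 is condensed with commercial 1-methoxy-1,3-bis(trimethylsilyloxy)buta-1,3-diene (TiCl4, CH2Cl2, −78 → 20 °C) to give methyl 6-hydroxy-3-methoxy-2,4-dimethylbenzoate F1.
- Benzylation (BnBr, K2CO3, DMF) gives methyl 6-(benzyloxy)-3-methoxy-2,4-dimethylbenzoate F2.
- LiAlH4 in refluxing THF gives [6-(benzyloxy)-3-methoxy-2,4-dimethylphenyl]methanol F3, and MnO2 gives 6-(benzyloxy)-3-methoxy-2,4-dimethylbenzaldehyde F4.
- 2,6-Dimethoxyphenyllithium (1,3-dimethoxybenzene, n-BuLi, THF) adds at −78 °C to give rac-[6-(benzyloxy)-3-methoxy-2,4-dimethylphenyl](2,6-dimethoxyphenyl)methanol F5.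
- Dess–Martin oxidation gives [6-(benzyloxy)-3-methoxy-2,4-dimethylphenyl](2,6-dimethoxyphenyl)methanone F6, and hydrogenolysis (H2, Pd/C, EtOAc) returns 12.
- A benzyl ether is used here rather than a silyl ether, because a silyl group next to the new alkoxide could migrate.

Step 8. The twisted photoenol may revert or close electrocyclically to a cyclobutenol faster than oxygen intercepts it. Hydrogen abstraction from the ortho methoxy groups may compete. Sensitised singlet oxygen may attack the electron-rich rings. The fallback sets out from 13 and comes back at 16. It replaces excited-state chemistry with ground-state polar functionalisation.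
- Compound 13 is lithiated with LiTMP as in step 9 to give 17.
- Quenching with hexachloroethane at −78 °C gives {6-[(tert-butyldimethylsilyl)oxy]-2-(chloromethyl)-3-methoxy-4-methylphenyl}(2,6-dimethoxyphenyl)methanone F7.
- A Kornblum-type oxidation with N-methylmorpholine N-oxide (NaI cat., MeCN, rt) gives 16.

Step 9. Deprotonation may be incomplete, or it may stray to the para methyl group or the outer ring. The hindered addition may reverse by retro-aldol. Proton transfer or O-to-O silyl migration may consume the anion. The fallback sets out from 16 and comes back at 18. It generates the nucleophile by metal insertion instead of deprotonation.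
- Part of 16 is reduced chemoselectively (NaBH4, THF/MeOH, −20 °C) to {6-[(tert-butyldimethylsilyl)oxy]-2-(hydroxymethyl)-3-methoxy-4-methylphenyl}(2,6-dimethoxyphenyl)methanone F8.
- An Appel reaction (CBr4, PPh3, CH2Cl2, 0 °C) gives {2-(bromomethyl)-6-[(tert-butyldimethylsilyl)oxy]-3-methoxy-4-methylphenyl}(2,6-dimethoxyphenyl)methanone F9.
- F9 is added with a second portion of 16 to activated zinc in THF (Barbier mode, a vinylogous Reformatsky reaction, since the C–Br bond is conjugated to the ketone through the ring) to give 18.

**Further compounds**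
F1 | step 6 | methyl 6-hydroxy-3-methoxy-2,4-dimethylbenzoate | COC(=O)c1c(O)cc(C)c(OC)c1C
F2 | step 6 | methyl 6-(benzyloxy)-3-methoxy-2,4-dimethylbenzoate | COC(=O)c1c(OCc2ccccc2)cc(C)c(OC)c1C
F3 | step 6 | [6-(benzyloxy)-3-methoxy-2,4-dimethylphenyl]methanol | OCc1c(OCc2ccccc2)cc(C)c(OC)c1C
F4 | step 6 | 6-(benzyloxy)-3-methoxy-2,4-dimethylbenzaldehyde | O=Cc1c(OCc2ccccc2)cc(C)c(OC)c1C
F5 | step 6 | rac-[6-(benzyloxy)-3-methoxy-2,4-dimethylphenyl](2,6-dimethoxyphenyl)methanol | COc1cccc(OC)c1C(O)c1c(OCc2ccccc2)cc(C)c(OC)c1C
F6 | step 6 | [6-(benzyloxy)-3-methoxy-2,4-dimethylphenyl](2,6-dimethoxyphenyl)methanone | COc1cccc(OC)c1C(=O)c1c(OCc2ccccc2)cc(C)c(OC)c1C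
F7 | step 8 | {6-[(tert-butyldimethylsilyl)oxy]-2-(chloromethyl)-3-methoxy-4-methylphenyl}(2,6-dimethoxyphenyl)methanone | COc1cccc(OC)c1C(=O)c1c(O[Si](C)(C)C(C)(C)C)cc(C)c(OC)c1CCl
F8 | step 9 | {6-[(tert-butyldimethylsilyl)oxy]-2-(hydroxymethyl)-3-methoxy-4-methylphenyl}(2,6-dimethoxyphenyl)methanone | COc1cccc(OC)c1C(=O)c1c(O[Si](C)(C)C(C)(C)C)cc(C)c(OC)c1CO
F9 | step 9 | {2-(bromomethyl)-6-[(tert-butyldimethylsilyl)oxy]-3-methoxy-4-methylphenyl}(2,6-dimethoxyphenyl)methanone | COc1cccc(OC)c1C(=O)c1c(O[Si](C)(C)C(C)(C)C)cc(C)c(OC)c1CBr
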